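All runs were generated by integration for an exercise.

**Charge ratio.** 100 free monomer are charged per initiator in this flask, so I write the initiator's balance first. Used once each, the initiator could put 1.00 % of the charge into chains. The green run reads 72.2 % on average from 2.08 d on. That is 72.3 monomer in chains per initiator charged, so the initiator works as a catalyst.

all flasks: initiator 0.50 mM

| run | free monomer | temperature | remark | time |
|---|---|---|---|---|
| green | 0.050 M | 20 °C | the very flask that is asked about, followed so far |  |
| red | 0.034 M | 15 °C | run made earlier |  |
| flask | 0.050 M | 20 °C |  | 8.0 d |

- green (time / d: monomer in chains / %, free monomer / %): 0.625: 57, 20; 1.25: 71, 4; 2.08: 70, 0; 3.00: 75, 1; 4.00: 73, 0; 5.00: 71, 0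
- red (time / h: monomer in chains / %, free monomer / %): 2.50: 4, 92; 6.00: 18, 72; 12.0: 37, 48; 20.0: 57, 25; 25.0: 60, 17; 30.0: 65, 13; 40.0: 73, 4

(standard deviation of a reading: 1.5 percentage points)

- south-west: at 8.0 d take out 90 % of the monomer in chains then present, then wait 4.0 d
- south: at 8.0 d raise the temperature by 10 K, then wait 4.0 d
- north-east: at 8.0 d add initiator, 100 % of the amount charged, then wait 4.0 d
- west: change nothing and wait 4.0 d more

- monomer in chains that was removed still counts
- the numbers in the tables scatter by 1.5 percentage points (one standard deviation)
- additions bring no volume worth counting

* monomer in chains, in percent of the free monomer first charged, at 8.0 d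
* which option adds most monomer in chains ("none" when 2 percentage points or less is all one gets) (south-west / south / north-east / west / none)
* monomer in chains present, with what was taken out counted in, in percent of the free monomer first charged, after north-east
* monomer in chains present, with what was taken out counted in, in percent of the free monomer first charged, after west

**Bench rule.** The bench rule says two things. A flask whose free monomer reads zero is finished, and a catalyst's amount changes speed, not yield. In the green run free monomer reads 0 % at 5.00 d, and the scatter of 1.5 percentage points lies below the margin of 2 points. Chains in the green run read from 70 % to 75 % over those days, with no drift I can see. So I commit to 72.2 % at 8.0 d, to no useful option, and to the same figure after north-east and after west.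

**The border.** The second half of the rule stops at the balance. The green run leaves 27.7 % of its charge outside chains, so I take free monomer to have two routes and the yield to follow a ratio of two rates. Chains over that share give the selectivity factor R = 2.60, as a reading. I assume the chain route scales with c(initiator) and the other route does not. Both runs have 0.50 mM of initiator, so the readings do not test this. R divided by c(initiator) is my chain ratio per initiator, ρ = 5.21 mM⁻¹. With free monomer and temperature held, I estimate the yield in chains at another initiator charge as R over one plus R, with R = ρ c(initiator).

**The result.** The forecast gave 72 %, none, 72 % and 72 %, and of the unseen share it said: “It therefore looks like a parallel, effectively irreversible side product rather than a reservoir.” The flask gives 72.2 %, none, 72.2 % after north-east and 72.2 % after west.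

    free monomer + initiator → living end + monomer in chains (k = 0.00254 L mol⁻¹ s⁻¹, Ea = 47.0 kJ mol⁻¹)
    free monomer + living end → monomer in chains + living end, rate k2*[living end]*[free monomer] (k = 0.0583 L mol⁻¹ s⁻¹, Ea = 51.0 kJ mol⁻¹)
    free monomer → uncatalysed product (k = 8.37 × 10⁻⁶ s⁻¹, Ea = 90.0 kJ mol⁻¹)
    2 living end → dead end (k = 0.00174 L mol⁻¹ s⁻¹, Ea = 56.0 kJ mol⁻¹)
    (constants at 20 °C)

**Two routes.** At 0.308 d in this flask, free monomer has a shorter half-life by the step with living end into chains, 0.31 d, than by the step into uncatalysed product, 0.96 d, a rate ratio of 3.1. At 8.00 d this flask holds 72.2 % in chains, 27.8 % uncatalysed product and 0 % free monomer. ρ times its c(initiator) gives back my green-run 2.60, which is no test. A neighbour flask, the same but for its initiator, has 3.0 × 10⁻⁴ M of it. There ρ gives R = 1.56, hence 60.9 % in chains. Computed, that neighbour flask holds 62.6 % in chains and 37.4 % uncatalysed product.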